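## Analysis of the target

The target 21 is a (2S)-flavanone: a chroman-4-one (rings A and C) with an unsubstituted phenyl ring B at C2. Ring A is fully substituted. Besides the fusion atoms C4a and C8a it carries hydroxyls at C5 and C7, a 3-methylbut-2-enoyl (senecioyl) group at C8 and, at C6, a methylene bridge to C3' of a 6-ethyl-4-hydroxy-5-methyl-2-pyranone. C2 is the only stereocentre, so only absolute configuration has to be controlled. It is benzylic and β to the C4 ketone, and base erodes it through reversible opening of ring C to the 2'-hydroxychalcone. The C8 enone lies next to the 7-OH and can close onto it by oxa-Michael addition; it is also reduced by hydride and by hydrogenation. The hydroxypyranone is a vinylogous acid with a lactone and acidic protons on the C6' ethyl group. The main difficulty is that C6 and C8 of a 5,7-dihydroxyflavanone are both flanked by two oxygen-bearing carbons and react alike with electrophiles, so bridge and acyl group cannot be placed cleanly by substitution. The strategy rests on the alternation C5(O)–C6(C)–C7(O)–C8(C) of ring A. C5 and C7 are carbonyl-derived and C6 and C8 are carbanion-derived, so ring A can be closed through C7–C8 and C5–C6 between a 4-pyranone that already is ring C and a propanoate that already holds the bridge.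

## Retrosynthetic reasoning

**C8–acyl bond.** The bond between C8 and the senecioyl carbonyl of 21 is cut last, giving 19 and acid chloride 20. C8 is the only unsubstituted carbon of ring A in 19, so no regiochemical question arises, and the enone never meets the reducing steps. The forward reaction must acylate carbon without closing the new enone onto the 7-OH and without opening ring C.

**Benzyl ether.** 19 comes from 18 by removal of a benzyl group from the pyranone oxygen. Benzyl is preferred to methyl here because it leaves by hydrogenolysis under neutral conditions at the flavanone stage, before the enone exists. A methyl ether would need nucleophilic or Lewis-acidic cleavage on a compound that already carries C2.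

**C2 stereocentre.** 18 is traced to the flat flavone 17 by adding hydrogen across C2=C3 under control of a chiral copper catalyst. This lets ring A be built with strong base while there is no stereocentre to lose. The forward reaction must pick one face of C2 and leave the pyranone alkenes alone.

**Ring A (key disconnection).** In 17 the bonds C7–C8 and C5–C6 are cut. This gives the pyranone ester 5, whose 2-methyl carbon becomes C8 and whose ester carbon becomes C5, and the propanoate 15, whose ester carbon becomes C7 and whose α-carbon becomes C6. The bridge is therefore bonded to C6 before ring A exists, and C8 can only carry hydrogen. The forward reaction is an intermolecular Claisen condensation followed by a Dieckmann closure and enolisation to the arene.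

**Pyranone ester 5.** Ring C is cut at C3–C(4) and O1–C6 (pyranone numbering) to methyl acetoacetate 3 and the ynoyl chloride 2, which comes from acid 1. One C-acylation and one ring closure onto the alkyne give the fully substituted pyranone with methyl and ester on adjacent carbons.

**Propanoate 15.** The benzyl group is removed to give 14, and the hydroxypyranone ring is cut at C4'–C5' and O1'–C2' to the malonyl dichloride 10 and the silyl enol ether 12 of ketone 11. The three-carbon ester arm sits on the malonyl carbon from the start, so C3' is never alkylated and over-alkylation cannot occur. 10 comes from the malonic acid 9, that from the mixed triester 8, and 8 from malonate 6 and acrylate 7. The tert-butyl and methyl esters of 8 keep the two kinds of carboxyl apart.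

## Alternatives that were turned down

**Alternative 1:** Ring C is cut at C3–C4. In the forward step a thiazolium-derived carbene turns the aldehyde of the tosylate A2 into an acyl anion equivalent (Breslow intermediate), which displaces the primary tosylate and closes ring C to the bis(methoxymethyl) ether A1.
- For: the C2 centre is bought from the chiral pool and is in place before ring closure, so no late asymmetric reaction on a complex substrate is needed. On this point it is stronger than the chosen route.
- Against: A1 has hydrogen at both C6 and C8, so the regiochemical problem of ring A is untouched. The aldehyde of A2 is flanked by two oxygen-bearing carbons and should add the carbene slowly. The tosylate can eliminate. The benzylic aryl ether in A2 is itself prone to ionisation when it is made.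
- Comparison: it builds one ring of the simplest member of the series and leaves the bridge, the acyl group and the pyranone still to do. The chosen route gives up the chiral-pool stereocentre but fixes the C6/C8 pattern by construction and joins both halves in the ring-forming step.

**Alternative 2:** Ring C is cut at C2–C3. The diazoketone A4 loses nitrogen on a chiral dirhodium tetracarboxylate (divalent rhodium), and the carbene inserts into a C–H bond of an ortho benzyloxy group to give the bis(benzyl) ether A3.
- For: one catalytic step sets C2 and closes ring C, and the benzyl groups serve as both reaction site and protection. For the stereocentre alone it is at least as direct as the chosen route.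
- Against: the ortho ether oxygen can attack the carbene to give an oxonium ylide that rearranges by benzyl shift (Stevens pathway). Addition to the electron-rich arenes can also compete. Six-membered C–H insertion usually gives lower selectivity than five-membered insertion. A3 again has C6 and C8 both open.
- Comparison: the chosen route offers control of ring A in place of the shorter ring C construction.

**Alternative 3:** The pyranone is cut at C4'–C5' and O1'–C2' and built last. The acid chloride A6, a lactone spanning C6 and O7 of the flavanone, C-acylates the enol of 3-pentanone A7 (the same compound as 11). The new enol oxygen then attacks the aryl lactone carbonyl, closing the pyranone and freeing the C7 phenol to give A5, which is identical with 19.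
- For: the pyranone never sees strong base and needs no protecting group. The aryl lactone is an activated ester and release of the phenol drives the ring switch. From A5 onward the endgame is the same as here, and A5 is reached without the reduction and deprotection steps. On step economy after the key step this alternative is stronger.
- Against: A6 must first be assembled on an intact (S)-flavanone with its carbon chain at C6 and not at C8, so the regiochemical problem is moved, not solved. An acid chloride α to a lactone carbonyl loses HCl to a ketene. C3 of the flavanone can be acylated, and C2 is exposed to acid chloride chemistry.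
- Comparison: the chosen route places the bridge with certainty and introduces C2 only after all strong-base chemistry, at the cost of three steps from 17 to 19.

Key step: step 9

Assumption: (S)-DTBM-SEGPHOS is written in step 10 as the ligand antipode taken to give the (S) centre; the sense of induction is to be fixed on a simple model 5,7-dihydroxyflavone, and the (R)-ligand is used if it proves opposite.

## Route

Step 1
Reactants: 1 phenylpropiolic acid
Product: 2 3-phenylprop-2-ynoyl chloride
Conditions: (COCl)2, DMF (cat.), CH2Cl2, 0 °C → 25 °C
Reagents that add atoms: oxalyl chloride, ClC(=O)C(Cl)=O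
Why: Acid chloride formation through the chloroiminium catalyst; the conjugated alkyne is inert under these conditions.

Step 2
Reactants: 3 methyl acetoacetate; 2 3-phenylprop-2-ynoyl chloride
Product: 5 methyl 2-methyl-4-oxo-6-phenyl-4H-pyran-3-carboxylate, via the C-acylated keto ester 4 (not isolated)
Conditions: MgCl2, pyridine, CH2Cl2, 0 °C → 25 °C; aq. HCl work-up; then TfOH (10 mol %), CH2Cl2, 25 °C
Reagents that add atoms: none
Why: C-Acylation of the magnesium chelate of the β-keto ester gives the enolised tricarbonyl compound 4; under acid the acetyl enol oxygen adds to the phenyl-bearing alkyne carbon of the protonated ynone (6-endo-dig oxa-Michael addition), the carbon that best carries positive charge, and the 4-pyranone results.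

Step 3
Reactants: 6 di-tert-butyl malonate; 7 methyl acrylate
Product: 8 1,1-di-tert-butyl 3-methyl propane-1,1,3-tricarboxylate
Conditions: KOtBu (5 mol %), t-BuOH, 25 °C, 6 in 1.5-fold excess
Reagents that add atoms: none
Why: Michael addition of the malonate anion to the acrylate under catalytic base; the tert-butyl esters resist exchange with the hindered alkoxide and the excess of 6 holds back double addition.

Step 4
Reactants: 8 1,1-di-tert-butyl 3-methyl propane-1,1,3-tricarboxylate
Product: 9 2-(3-methoxy-3-oxopropyl)propanedioic acid
Conditions: CF3CO2H, CH2Cl2, 25 °C
Reagents that add atoms: none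
Why: Acidolysis of the tert-butyl esters through the tert-butyl cation leaves the methyl ester untouched; evaporation at ambient temperature avoids decarboxylation of the malonic acid.

Step 5
Reactants: 9 2-(3-methoxy-3-oxopropyl)propanedioic acid
Product: 10 2-(3-methoxy-3-oxopropyl)propanedioyl dichloride
Conditions: SOCl2 (neat), 50 °C
Reagents that add atoms: thionyl chloride, O=S(Cl)Cl
Why: Acid chloride formation with thionyl chloride, the standard entry to substituted malonyl dichlorides; the methyl ester is inert.

Step 6
Reactants: 11 3-pentanone
Product: 12 3-(trimethylsilyloxy)pent-2-ene (E/Z mixture)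
Conditions: Me3SiOTf, Et3N, Et2O, 0 °C
Reagents that add atoms: trimethylsilyl trifluoromethanesulfonate, C[Si](C)(C)OS(=O)(=O)C(F)(F)F
Why: Silyl enol ether formation by soft enolisation; the ketone is symmetrical, so one regioisomer forms, and the alkene geometry is lost in step 7.

Step 7
Reactants: 10 2-(3-methoxy-3-oxopropyl)propanedioyl dichloride; 12 3-(trimethylsilyloxy)pent-2-ene
Product: 14 methyl 3-(6-ethyl-4-hydroxy-5-methyl-2-oxo-2H-pyran-3-yl)propanoate, via the open-chain diketo acid chloride 13 (not isolated)
Conditions: Et2O, −78 °C → 25 °C
Reagents that add atoms: none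
Why: The malonyl dichloride loses HCl to a chlorocarbonyl ketene that C-acylates the silyl enol ether without a Lewis acid; the enol oxygen of 13 then closes on the second acid chloride and the pyran-2,4-dione enolises to the 4-hydroxy-2-pyranone (pyranone synthesis from a silyl enol ether and a malonyl dichloride). The plain methyl ester does not acylate the enol ether under these conditions.

Step 8
Reactants: 14 methyl 3-(6-ethyl-4-hydroxy-5-methyl-2-oxo-2H-pyran-3-yl)propanoate
Product: 15 methyl 3-[4-(benzyloxy)-6-ethyl-5-methyl-2-oxo-2H-pyran-3-yl]propanoate
Conditions: BnBr, K2CO3, acetone, 56 °C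
Reagents that add atoms: benzyl bromide, BrCc1ccccc1
Why: O-Alkylation of the vinylogous acid (Williamson type); C3' is blocked, and alkyl halide with carbonate favours the 4-alkoxy-2-pyranone over the 2-alkoxy-4-pyranone isomer, which would be separated.

Step 9
Reactants: 5 methyl 2-methyl-4-oxo-6-phenyl-4H-pyran-3-carboxylate; 15 methyl 3-[4-(benzyloxy)-6-ethyl-5-methyl-2-oxo-2H-pyran-3-yl]propanoate
Product: 17 6-{[4-(benzyloxy)-6-ethyl-5-methyl-2-oxo-2H-pyran-3-yl]methyl}-5,7-dihydroxyflavone, via the Claisen ketone 16 (not isolated)
Conditions: 5 (2.2 equiv), LiN(SiMe3)2 (2.2 equiv), THF, −78 °C; add 15, −78 → 0 °C; then LiN(iPr)2 (3.5 equiv), −78 → 25 °C; 1 M HCl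
Reagents that add atoms: none
Why: LiN(SiMe3)2 removes a proton from the 2-methyl group of 5, which is vinylogous to both the ring ketone and the 3-ester, and the dienolate attacks the ester of 15 through its terminal carbon because attack through C3 would break the pyranone conjugation. Collapse of the adduct gives ketone 16, whose doubly activated CH2 is deprotonated at once by the second equivalent of the carbanion of 5; this pulls the Claisen equilibrium forward and keeps free amide base away from the enolisable ester. The silylamide is not expected to be basic enough for the next proton, so LiN(iPr)2 is added to deprotonate the far α-carbon of this enolate (dianion of a vinylogous β-diketone), and the localised carbanion closes on the neighbouring 3-ester in a 6-exo-trig Dieckmann step; loss of methoxide and enolisation give ring A as its bis-phenoxide, an irreversible sink. The closest known reaction types are the lateral Claisen condensation of 2-methyl-4-pyranones and chromones with esters, the Claisen–Dieckmann benzannulation of ortho-toluate carbanions to 1,3-dihydroxyarenes, and the terminal acylation of β-diketone dianions by esters. No stereocentre is formed. Regiochemistry is fixed by connectivity: the carbon that holds the bridge becomes C6 and the former methyl carbon becomes unsubstituted C8, while closure onto the ring ketone would give a bridged bicycle with a bridgehead alkene and is not expected. The unhindered side-chain ester of 15 is the preferred electrophile over the fully substituted benzyloxypyranone, and deprotonation of the 6'-ethyl group by LiN(iPr)2 is reversible and has no electrophile within reach.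

Step 10
Reactants: 17 6-{[4-(benzyloxy)-6-ethyl-5-methyl-2-oxo-2H-pyran-3-yl]methyl}-5,7-dihydroxyflavone
Product: 18 (2S)-6-{[4-(benzyloxy)-6-ethyl-5-methyl-2-oxo-2H-pyran-3-yl]methyl}-5,7-dihydroxyflavanone
Conditions: Cu(OAc)2 (5 mol %), (S)-DTBM-SEGPHOS (5.5 mol %), (EtO)2MeSiH, t-BuOH, toluene–THF, 25 °C; then NH4F, MeOH
Reagents that add atoms: none
Why: Copper hydride conjugate reduction (asymmetric 1,4-hydrosilylation) of the chromone C2=C3 bond: Cu(OAc)2 (divalent copper) is reduced by the silane to the bisphosphine copper hydride (monovalent copper), which delivers hydride to C2 on the face selected by the chiral ligand (catalyst control), and t-BuOH protonates the copper enolate at C3. The tetrasubstituted pyranone alkenes should not compete, and phenols silylated in the flask are freed by the fluoride work-up.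

Step 11
Reactants: 18 (2S)-6-{[4-(benzyloxy)-6-ethyl-5-methyl-2-oxo-2H-pyran-3-yl]methyl}-5,7-dihydroxyflavanone
Product: 19 (2S)-6-[(6-ethyl-4-hydroxy-5-methyl-2-oxo-2H-pyran-3-yl)methyl]-5,7-dihydroxyflavanone
Conditions: H2 (1 atm), Pd/C (10 wt % Pd), EtOAc–MeOH, 25 °C
Reagents that add atoms: none
Why: Hydrogenolysis of the benzyl vinylogous ester under neutral conditions; the ketone, the tetrasubstituted pyranone and the C2–O1 bond should survive at ambient pressure, and C2 is not touched.

Step 12
Reactants: 19 (2S)-6-[(6-ethyl-4-hydroxy-5-methyl-2-oxo-2H-pyran-3-yl)methyl]-5,7-dihydroxyflavanone; 20 3-methylbut-2-enoyl chloride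
Product: 21 (2S)-6-[(6-ethyl-4-hydroxy-5-methyl-2-oxo-2H-pyran-3-yl)methyl]-5,7-dihydroxy-8-(3-methylbut-2-enoyl)flavanone
Conditions: TiCl4, CH2Cl2–MeNO2, −20 → 0 °C; cold 1 M HCl
Reagents that add atoms: none
Why: Friedel–Crafts acylation at C8, the only unsubstituted carbon of ring A, activated by 7-OH, O1 and 5-OH; the titanium phenoxide at O7 directs acylation to the ortho carbon and then holds the product as a six-membered chelate, which should keep the phenol oxygen off the enone at low temperature. No base is present, so C2 keeps its configuration, and any enol ester formed at the pyranone hydroxyl is cleaved in the acidic aqueous work-up.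

## Compound list

1 | phenylpropiolic acid | OC(=O)C#Cc1ccccc1 | starting material
2 | 3-phenylprop-2-ynoyl chloride | ClC(=O)C#Cc1ccccc1 | intermediate
3 | methyl acetoacetate | COC(=O)CC(C)=O | starting material
4 | methyl 2-acetyl-3-oxo-5-phenylpent-4-ynoate | COC(=O)C(C(C)=O)C(=O)C#Cc1ccccc1 | intermediate
5 | methyl 2-methyl-4-oxo-6-phenyl-4H-pyran-3-carboxylate | COC(=O)c1c(C)oc(-c2ccccc2)cc1=O | intermediate
6 | di-tert-butyl malonate | CC(C)(C)OC(=O)CC(=O)OC(C)(C)C | starting material
7 | methyl acrylate | C=CC(=O)OC | starting material
8 | 1,1-di-tert-butyl 3-methyl propane-1,1,3-tricarboxylate | COC(=O)CCC(C(=O)OC(C)(C)C)C(=O)OC(C)(C)C | intermediate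
9 | 2-(3-methoxy-3-oxopropyl)propanedioic acid | COC(=O)CCC(C(=O)O)C(=O)O | intermediate
10 | 2-(3-methoxy-3-oxopropyl)propanedioyl dichloride | COC(=O)CCC(C(Cl)=O)C(Cl)=O | intermediate
11 | 3-pentanone | CCC(=O)CC | starting material
12 | 3-(trimethylsilyloxy)pent-2-ene (E/Z mixture) | CCC(=CC)O[Si](C)(C)C | intermediate
13 | methyl 4-(chlorocarbonyl)-6-methyl-5,7-dioxononanoate | CCC(=O)C(C)C(=O)C(C(Cl)=O)CCC(=O)OC | intermediate
14 | methyl 3-(6-ethyl-4-hydroxy-5-methyl-2-oxo-2H-pyran-3-yl)propanoate | CCc1oc(=O)c(CCC(=O)OC)c(O)c1C | intermediate
15 | methyl 3-[4-(benzyloxy)-6-ethyl-5-methyl-2-oxo-2H-pyran-3-yl]propanoate | CCc1oc(=O)c(CCC(=O)OC)c(OCc2ccccc2)c1C | intermediate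
16 | methyl 2-{4-[4-(benzyloxy)-6-ethyl-5-methyl-2-oxo-2H-pyran-3-yl]-2-oxobutyl}-4-oxo-6-phenyl-4H-pyran-3-carboxylate | CCc1oc(=O)c(CCC(=O)Cc2oc(-c3ccccc3)cc(=O)c2C(=O)OC)c(OCc2ccccc2)c1C | intermediate
17 | 6-{[4-(benzyloxy)-6-ethyl-5-methyl-2-oxo-2H-pyran-3-yl]methyl}-5,7-dihydroxyflavone | CCc1oc(=O)c(Cc2c(O)cc3oc(-c4ccccc4)cc(=O)c3c2O)c(OCc2ccccc2)c1C | intermediate
18 | (2S)-6-{[4-(benzyloxy)-6-ethyl-5-methyl-2-oxo-2H-pyran-3-yl]methyl}-5,7-dihydroxyflavanone | CCc1oc(=O)c(Cc2c(O)cc3c(c2O)C(=O)C[C@@H](c2ccccc2)O3)c(OCc2ccccc2)c1C | intermediate
19 | (2S)-6-[(6-ethyl-4-hydroxy-5-methyl-2-oxo-2H-pyran-3-yl)methyl]-5,7-dihydroxyflavanone | CCc1oc(=O)c(Cc2c(O)cc3c(c2O)C(=O)C[C@@H](c2ccccc2)O3)c(O)c1C | intermediate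
20 | 3-methylbut-2-enoyl chloride | CC(C)=CC(Cl)=O | starting material
21 | (2S)-6-[(6-ethyl-4-hydroxy-5-methyl-2-oxo-2H-pyran-3-yl)methyl]-5,7-dihydroxy-8-(3-methylbut-2-enoyl)flavanone | CCc1oc(=O)c(Cc2c(O)c(C(=O)C=C(C)C)c3c(c2O)C(=O)C[C@@H](c2ccccc2)O3)c(O)c1C | target

## Step count and least certain steps

Total: 12 steps. Longest linear sequence: 9 steps (3, 4, 5, 7, 8, 9, 10, 11, 12).

**Step 9 (key step).**
- What may go wrong: proton transfer may win over carbon–carbon bond formation, because the carbanion of 5 is strongly stabilised and a methyl ester is a modest electrophile. The second deprotonation may stay incomplete, so that the sequence stalls at 16. The carbanion of 5 may also condense with itself.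
- Fallback, from 15 back to 17: 15 is treated with N,O-dimethylhydroxylamine hydrochloride and i-PrMgCl (THF, −20 °C) to give 3-[4-(benzyloxy)-6-ethyl-5-methyl-2-oxo-2H-pyran-3-yl]-N-methoxy-N-methylpropanamide F1. The lateral carbanion of 5 (LiN(SiMe3)2, THF, −78 °C) adds to F1 to form a chelated adduct that survives until work-up, so ketone 16 is released only on quenching and is isolated. In a separate operation 16 is closed with NaH in refluxing 1,2-dimethoxyethane, the conditions of terminal acylation of β-diketones through their dianions, to give 17. This separates the intermolecular bond formation from the proton-transfer problem.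

**Step 12.**
- What may go wrong: conjugate closure of the 7-OH onto the new enone, addition of HCl to the enone, O-acylation in place of C-acylation, and Lewis-acid opening of ring C with loss of configuration at C2.
- Fallback, from 19 to 21: 19 is iodinated at C8 with N-iodosuccinimide (MeCN, 0 °C) to give (2S)-6-[(6-ethyl-4-hydroxy-5-methyl-2-oxo-2H-pyran-3-yl)methyl]-5,7-dihydroxy-8-iodoflavanone F2. A carbonylative Stille coupling of F2 with tributyl(2-methylprop-1-en-1-yl)stannane under CO (1 atm) with PdCl2(PPh3)2 (divalent palladium precatalyst) in DMF at 60 °C then installs the enone under neutral conditions and gives 21.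

**Step 10.**
- What may go wrong: slow hydride transfer to an electron-rich, hydrogen-bonded vinylogous ester, protonolysis of the copper hydride by the phenols, further reduction of the ketone, and poor facial discrimination at C2.
- Fallback, from 18 of insufficient enantiomeric purity (or racemic 18 made with an achiral bisphosphine) back to 18: kinetic resolution by asymmetric transfer hydrogenation with RuCl(p-cymene)(TsDPEN) (divalent ruthenium) in HCO2H–Et3N. The catalyst enantiomer is chosen so that the (2R)-ketone is reduced to the cis alcohol 4-(benzyloxy)-6-ethyl-5-methyl-3-{[(2R,4R)-4,5,7-trihydroxy-2-phenylchroman-6-yl]methyl}-2H-pyran-2-one F3, and (2S)-18 is recovered by chromatography.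

**Step 7.**
- What may go wrong: oligomerisation of the chlorocarbonyl ketene, O-acylation of the enol ether, or loss of the silyl group to HCl before acylation.
- Fallback, from 12 back to 14: 12 is condensed with unsubstituted malonyl dichloride (Et2O, −78 → 25 °C) to give 6-ethyl-4-hydroxy-5-methyl-2H-pyran-2-one F4. The arm is then attached by Michael addition of F4 to methyl acrylate 7 (Et3N, MeCN, 60 °C) to give 14. This is shorter, but it is kept in reserve because a second conjugate addition at C3' can follow the first.

## Further compounds

F1 | step 9 | 3-[4-(benzyloxy)-6-ethyl-5-methyl-2-oxo-2H-pyran-3-yl]-N-methoxy-N-methylpropanamide | CCc1oc(=O)c(CCC(=O)N(C)OC)c(OCc2ccccc2)c1C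
F2 | step 12 | (2S)-6-[(6-ethyl-4-hydroxy-5-methyl-2-oxo-2H-pyran-3-yl)methyl]-5,7-dihydroxy-8-iodoflavanone | CCc1oc(=O)c(Cc2c(O)c(I)c3c(c2O)C(=O)C[C@@H](c2ccccc2)O3)c(O)c1C
F3 | step 10 | 4-(benzyloxy)-6-ethyl-5-methyl-3-{[(2R,4R)-4,5,7-trihydroxy-2-phenylchroman-6-yl]methyl}-2H-pyran-2-one | CCc1oc(=O)c(Cc2c(O)cc3c(c2O)[C@H](O)C[C@H](c2ccccc2)O3)c(OCc2ccccc2)c1C
F4 | step 7 | 6-ethyl-4-hydroxy-5-methyl-2H-pyran-2-one | CCc1oc(=O)cc(O)c1C
A1 | alternative 1 | (S)-5,7-bis(methoxymethoxy)flavanone | O=C1C[C@@H](c2ccccc2)Oc2cc(OCOC)cc(OCOC)c12
A2 | alternative 1 | 2,4-bis(methoxymethoxy)-6-{[(1R)-1-phenyl-2-(tosyloxy)ethyl]oxy}benzaldehyde | Cc1ccc(cc1)S(=O)(=O)OC[C@@H](c1ccccc1)Oc1cc(OCOC)cc(OCOC)c1C=O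
A3 | alternative 2 | (S)-5,7-bis(benzyloxy)flavanone | O=C1C[C@@H](c2ccccc2)Oc2cc(OCc3ccccc3)cc(OCc3ccccc3)c12
A4 | alternative 2 | 2-diazo-1-[2,4,6-tris(benzyloxy)phenyl]ethan-1-one | [N-]=[N+]=CC(=O)c1c(OCc2ccccc2)cc(OCc2ccccc2)cc1OCc1ccccc1
A5 | alternative 3 | (2S)-6-[(6-ethyl-4-hydroxy-5-methyl-2-oxo-2H-pyran-3-yl)methyl]-5,7-dihydroxyflavanone (identical with 19) | CCc1oc(=O)c(Cc2c(O)cc3c(c2O)C(=O)C[C@@H](c2ccccc2)O3)c(O)c1C
A6 | alternative 3 | (2S)-5-hydroxyflavanone carrying a C6–CH2–CH(COCl)–C(=O)–O7 lactone (acid chloride on the lactone α-carbon) | O=C1C[C@@H](c2ccccc2)Oc2cc3OC(=O)C(C(Cl)=O)Cc3c(O)c12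
A7 | alternative 3 | 3-pentanone (identical with 11) | CCC(=O)CC
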